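**Retrosynthetic overview**

1. The target is an enolized bicyclo[3.3.1]nonane-2,4,9-trione with the C7 prenyl group endo (7-epi-clusianone framework). Its last C–C bond is made by exo-face hydroboration of a C7 exocyclic methylene and B-alkyl Suzuki–Miyaura coupling, which puts H exo and prenyl endo.
2. The 7-methylidene bicycle is opened in its cyclohexanone ring (C1–C8–C7–C6–C5–C9) at C5–C6 (palladium allylic alkylation) and at C1–C8 (Claisen [3,3] shift). This leads back to a flat, achiral aryl ether of 3,5-diprenyl-2,4,6-trihydroxybenzophenone, and both bonds are made in one pot.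
3. Enabling feature: C9 carries the one oxygen (O9) lying between the two prenylated, homotopic ring carbons C1 and C5, and C6–C7–C8 is a 2-methylenepropane-1,3-diyl unit with CMe2 (C8) at one end. Anchored on O9 by a CH2 end, the unit is turned round by the [3,3] shift so that CMe2 bonds to C1 (two quaternary carbons); the allyl carbonate left over has two CH2 termini and closes on C5.
4. The ether comes from the diprenylated benzophenone (one step from 2,4,6-trihydroxybenzophenone) and mono-Boc 2-isopropylidenepropane-1,3-diol (two steps from diethyl isopropylidenemalonate) by Mitsunobu coupling.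
5. Ring order: the phloroglucinol ring (C1–C2–C3–C4–C5–C9) is bought as an arene and dearomatized; the ring C1–C8–C7–C6–C5–C9 is closed last. C1 is set by a chiral ammonium ion pair, C5 by the tether, C7 by the bicycle.

Key step: step 5

Remark: the enolized triketone is treated as one compound in all its tautomers. Atom numbers are C1 (bridgehead bonded to CMe2 = C8), C2–C3–C4 (benzoyl-bearing diketone bridge), C5, C6 (CH2), C7, C9 (bridging ketone), with O2, O4, O9 on those carbons; stereodescriptors refer to this numbering and the drawn tautomer.

Step 1
Reactants: 1 2,4,6-trihydroxybenzophenone; 2 prenyl bromide (1-bromo-3-methylbut-2-ene, 2 equiv)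
Product: 3 3,5-bis(3-methylbut-2-enyl)-2,4,6-trihydroxybenzophenone (clusiaphenone B)
Conditions: KOH (aq., 10%), 0 °C
Reagents that add atoms: none
Why: Double C-prenylation of the phloroglucinol phenoxide (Friedel–Crafts-type C-alkylation) in aqueous base, where water favours C- over O-alkylation and the two free ring positions are equivalent; no stereocentre is formed.

Step 2
Reactants: 4 diethyl isopropylidenemalonate
Product: 5 2-(propan-2-ylidene)propane-1,3-diol
Conditions: i-Bu2AlH (5 equiv), CH2Cl2, −78 to 0 °C; aq. potassium sodium tartrate
Reagents that add atoms: none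
Why: 1,2-Reduction of both ester groups of the alkylidene malonate by i-Bu2AlH, which should leave the tetrasubstituted alkene untouched and give the symmetrical bis-allylic diol; no stereocentre.

Step 3
Reactants: 5 2-(propan-2-ylidene)propane-1,3-diol
Product: 6 tert-butyl [2-(hydroxymethyl)-3-methylbut-2-en-1-yl] carbonate
Conditions: Boc2O (1.0 equiv), DMAP (cat.), CH2Cl2, 0 °C
Reagents that add atoms: di-tert-butyl dicarbonate, CC(C)(C)OC(=O)OC(=O)OC(C)(C)C
Why: Statistical mono-carbonate formation (DMAP-catalysed acylation) on a symmetrical diol whose two hydroxymethyl groups are equivalent, so only one mono-carbonate can form and recovered diol is recycled; no stereocentre.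

Step 4
Reactants: 3 clusiaphenone B; 6 tert-butyl [2-(hydroxymethyl)-3-methylbut-2-en-1-yl] carbonate
Product: 7 aryl ether of 3 at O9 (the hydroxyl para to benzoyl, between the two prenyls) carrying the 2-(tert-butoxycarbonyloxymethyl)-3-methylbut-2-en-1-yl group
Conditions: PPh3, DIAD, THF, 0 °C to rt
Reagents that add atoms: none
Why: Mitsunobu etherification should take the most acidic and only non-chelated phenol of 3 (both ortho hydroxyls are hydrogen-bonded to the benzoyl carbonyl), with SN2 attack at the primary carbinol carbon preferred over SN2′ attack at the CMe2 end; the ether is achiral.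

Step 5
Reactants: 7 aryl ether
Product: 9 (1S,5R)-3-[hydroxy(phenyl)methylidene]-8,8-dimethyl-7-methylidene-1,5-bis(3-methylbut-2-enyl)bicyclo[3.3.1]nonane-2,4,9-trione, via Claisen dienone 8 (not isolated)
Conditions: N-(9-anthracenylmethyl)cinchonidinium chloride (10 mol %; the cinchoninium pseudo-enantiomer if the sense of induction requires it), Cs2CO3 (1.2 equiv), toluene, 40 °C; after consumption of 7: Pd(PPh3)4 (5 mol %), 25 °C; 1 M HCl work-up
Reagents that add atoms: none
Why: Proposed new method: deprotonation of an ortho hydroxyl of 7 makes the adjacent prenyl-bearing ring carbon an enolate carbon, and inside a tight ion pair with the chiral cinchonidinium cation this carbon (C1) should attack the CMe2 end of the tetrasubstituted allyl ether through a six-membered cyclic transition state while O9 leaves as a vinylogous carboxylate (anion-accelerated aromatic Claisen [3,3] shift), giving dienone 8; the closest known reaction types are the thermal ortho-Claisen rearrangement of prenyl aryl ethers to reverse-prenyl dienones and the enantioselective alkylative dearomatization of this acylphloroglucinol class under cinchona ammonium ion pairing, which poses the same stereochemical question. The concerted shift can only deliver the fully substituted allyl terminus, so the most hindered bond C1–C8 (two quaternary carbons) is made regiospecifically, and the chiral cation, by choosing between the two enantiotopic faces of a prenylated ortho carbon, sets C1 (S). Zerovalent palladium then ionizes the allylic tert-butyl carbonate of 8 to a 2-substituted π-allyl complex, and outer-sphere attack of the prenyl-bearing enolate carbon C5 on an allyl terminus (Tsuji–Trost C-alkylation, as in palladium-catalysed dearomative allylic annulations of acylphloroglucinols) closes the six-membered ring C1–C8–C7–C6–C5–C9 with C7 in the ring and its alkene left exocyclic. After the shift both allyl termini are CH2 groups, so either attack gives 9, whereas allylation without the shift would join the ring to the CH2 end and lose the C1–CMe2 bond. C5 (R) is set by C1, because the three-carbon tether can reach C5 only on its own face of the ring (1,3-cis bridge). The closure needs C- over O-allylation and C5 over C3 attack: O-allylated vinylogous esters re-ionize under zerovalent palladium and drain to the C-alkylated bicycle, and C3 is protected by its chelated benzoyl group and by the loss of enol conjugation that alkylation there would cost.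

Step 6
Reactants: 9 7-methylidene bicyclic trione; 10 1-bromo-2-methylprop-1-ene
Product: 12 (1S,5R,7S)-3-[hydroxy(phenyl)methylidene]-8,8-dimethyl-1,5,7-tris(3-methylbut-2-enyl)bicyclo[3.3.1]nonane-2,4,9-trione (target; C7 prenyl endo), via alkylborane 11 (not isolated)
Conditions: 9-BBN (2.5 equiv), THF, 0 °C to rt; then 10 (2 equiv), PdCl2(dppf) (5 mol %), K3PO4 (aq.), DMF, 50 °C; 1 M HCl work-up
Reagents that add atoms: 9-borabicyclo[3.3.1]nonane (9-BBN), [H]B1C2CCCC1CCC2 (its boron unit is carried by 11 only; it supplies the hydrogen at C7 of 12)
Why: One-pot hydroboration and B-alkyl Suzuki–Miyaura coupling: 9-BBN should select the 1,1-disubstituted exocyclic alkene over the three trisubstituted prenyl alkenes and add from the exo face of C7, because the endo face looks into the cleft under the C2–C3–C4 bridge (the usual exo attack on 7-methylidene- and 7-oxo-bicyclo[3.3.1]nonanes), so that hydrogen enters exo and the CH2–B arm, converted with retention into the prenyl group by coupling with alkenyl bromide 10, is endo (7S), while the acidic enol only consumes one equivalent of borane as a boron chelate that is cleaved on acidic work-up.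

**Compound list**

1 | 2,4,6-trihydroxybenzophenone | O=C(c1ccccc1)c1c(O)cc(O)cc1O | starting material
2 | prenyl bromide (1-bromo-3-methylbut-2-ene) | CC(C)=CCBr | starting material
3 | 3,5-bis(3-methylbut-2-enyl)-2,4,6-trihydroxybenzophenone (clusiaphenone B; achiral) | CC(C)=CCc1c(O)c(CC=C(C)C)c(O)c(C(=O)c2ccccc2)c1O | intermediate
4 | diethyl isopropylidenemalonate (diethyl 2-(propan-2-ylidene)propanedioate) | CCOC(=O)C(=C(C)C)C(=O)OCC | starting material
5 | 2-(propan-2-ylidene)propane-1,3-diol | CC(C)=C(CO)CO | intermediate
6 | tert-butyl [2-(hydroxymethyl)-3-methylbut-2-en-1-yl] carbonate | CC(C)=C(CO)COC(=O)OC(C)(C)C | intermediate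
7 | aryl ether: 3 alkylated on O9 (hydroxyl para to benzoyl, between the prenyls) with the 2-(tert-butoxycarbonyloxymethyl)-3-methylbut-2-en-1-yl group; achiral | CC(C)=CCc1c(OCC(COC(=O)OC(C)(C)C)=C(C)C)c(CC=C(C)C)c(O)c(C(=O)c2ccccc2)c1O | intermediate
8 | Claisen dienone: dearomatized ring in which the prenyl-bearing carbon C1 also carries the 3-(tert-butoxycarbonyloxymethyl)-2-methylbut-3-en-2-yl group; (S) at C1 | OC1=C(CC=C(C)C)C(=O)/C(=C(/O)c2ccccc2)C(=O)[C@@]1(CC=C(C)C)C(C)(C)C(=C)COC(=O)OC(C)(C)C | intermediate
9 | (1S,5R)-3-[hydroxy(phenyl)methylidene]-8,8-dimethyl-7-methylidene-1,5-bis(3-methylbut-2-enyl)bicyclo[3.3.1]nonane-2,4,9-trione | C=C1C[C@@]2(CC=C(C)C)C(=O)/C(=C(/O)c3ccccc3)C(=O)[C@](CC=C(C)C)(C2=O)C1(C)C | intermediate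
10 | 1-bromo-2-methylprop-1-ene | CC(C)=CBr | starting material
11 | alkylborane: 9 with an endo CH2–(9-BBN) group at C7 (7S) and the enol oxygen as its 9-BBN borinate | B1(C2CCCC1CCC2)C[C@H]3C[C@@]4(CC=C(C)C)C(=O)/C(=C(/OB5C6CCCC5CCC6)c7ccccc7)C(=O)[C@](CC=C(C)C)(C4=O)C3(C)C | intermediate
12 | (1S,5R,7S)-3-[hydroxy(phenyl)methylidene]-8,8-dimethyl-1,5,7-tris(3-methylbut-2-enyl)bicyclo[3.3.1]nonane-2,4,9-trione; C7 prenyl endo (cis to the C2–C3–C4 bridge) | CC(C)=CC[C@H]1C[C@@]2(CC=C(C)C)C(=O)/C(=C(/O)c3ccccc3)C(=O)[C@](CC=C(C)C)(C2=O)C1(C)C | target

Total step count: 6. Longest linear sequence: 5 steps (4 → 5 → 6 → 7 → 9 → 12).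

**Steps most likely to fail**

First, step 5, the proposed method. The chiral ion pair may fail to bias which of the two enantiotopic faces of an ortho carbon receives the allyl group, because a racemic background shift of the caesium salt competes. The tetrasubstituted allyl ether may also ionize and recombine through its CH2 end (1,3-shift), or migrate on to the benzoyl-bearing para carbon. The fallback sets out from 7 and returns at 9. Heat 7 in toluene at 110 °C without base (thermal ortho-Claisen rearrangement) to the racemic Claisen dienone F1. Cool, then add Pd(PPh3)4 and Cs2CO3 for the same Tsuji–Trost closure to the racemic bicyclic trione F2. Separate the enantiomers of F2 by preparative chromatography on a chiral stationary phase (or by crystallization of a cinchonidine salt of this vinylogous acid) to obtain 9.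

Second, step 6. The borane may be diverted by the acidic enol and the carbonyl groups (over-reduction, or a boron chelate that survives work-up). The hindered alkylborane may transfer its alkyl group to palladium so slowly that protodeboronation competes. Facial leakage in the hydroboration would in addition give the 7-exo epimer. The fallback sets out from 9 and returns at 12. Methylate the enol with Me3SiCHN2 (MeOH/toluene) to the methyl enol ether F3 (either O-methyl regioisomer serves). Hydroborate with 9-BBN to the alkylborane F4 and couple with 10 as before to the methyl enol ether F5. Demethylate with LiCl in DMSO at 120 °C (nucleophilic O-demethylation of the vinylogous ester) to 12.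

Third, step 4. The doubly flanked phenol may react sluggishly, so that C-alkylation of the phloroglucinol ring or reaction at a chelated hydroxyl competes. The fallback sets out from 1 and 6 and returns at 7, reversing the order of events. Carry out the Mitsunobu reaction (PPh3, DIAD, THF) on the unhindered para hydroxyl of 1 to give the para-ether F6. Then introduce the two prenyl groups at the only two free ring positions with 2 (NaH, toluene; C-alkylation of the phenoxide in a non-polar medium) to reach 7.

Further compounds
F1 | step 5 | racemic Claisen dienone (racemate of 8) | OC1=C(CC=C(C)C)C(=O)/C(=C(/O)c2ccccc2)C(=O)C1(CC=C(C)C)C(C)(C)C(=C)COC(=O)OC(C)(C)C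
F2 | step 5 | racemic 7-methylidene bicyclic trione (racemate of 9) | C=C1CC2(CC=C(C)C)C(=O)/C(=C(/O)c3ccccc3)C(=O)C(CC=C(C)C)(C2=O)C1(C)C
F3 | step 6 | methyl enol ether of 9 (OMe on the ring carbon next to C5; configuration as in 9) | C=C1C[C@@]2(CC=C(C)C)C(OC)=C(C(=O)c3ccccc3)C(=O)[C@](CC=C(C)C)(C2=O)C1(C)C
F4 | step 6 | alkylborane of F3 (endo CH2–(9-BBN) at C7) | B1(C2CCCC1CCC2)C[C@H]3C[C@@]4(CC=C(C)C)C(OC)=C(C(=O)c5ccccc5)C(=O)[C@](CC=C(C)C)(C4=O)C3(C)C
F5 | step 6 | methyl enol ether of 12 (C7 prenyl endo) | CC(C)=CC[C@H]1C[C@@]2(CC=C(C)C)C(OC)=C(C(=O)c3ccccc3)C(=O)[C@](CC=C(C)C)(C2=O)C1(C)C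
F6 | step 4 | para-ether of 1 with the 2-(tert-butoxycarbonyloxymethyl)-3-methylbut-2-en-1-yl group | O=C(c1ccccc1)c1c(O)cc(OCC(COC(=O)OC(C)(C)C)=C(C)C)cc1O
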